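**Retrosynthetic overview**

1. The route rests on the ring A 5,6-catechol: C8a, which carries O1, lies para to the C6 hydroxyl and is the β-carbon of both the C5 oxygen function and the C4 carbonyl. It therefore becomes a conjugate acceptor once the catechol is oxidised to the ortho-quinone.
2. O1–C8a (ring C) is cut last, back to the open-chain (2R,3R)-β-hydroxy-α-methoxy ketone 9; the forward step is anodic catechol oxidation with 6-endo oxa-Michael closure.
3. C2–C3 is cut by an anti-selective asymmetric boron aldol between aryl methoxymethyl ketone 4 and O-benzylisovanillin 5. Both stereocentres are set here, and the three benzyl ethers are removed by hydrogenolysis.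
4. Ketone 4 comes from 2,3-dihydroxy-4-methoxybenzaldehyde 1 by benzylation, methoxymethyl Grignard addition and oxidation.
5. Rings A and B are bought; ring C is the only ring formed, in the final step.

Key step: step 6

Assumption: the enantiomer of the menthone-derived borane that sends the E-enolate to the Si face of aldehyde 5 is fixed in a trial run and the route is written for it; the reagent, bis(menthylmethyl)boron chloride, (MenthCH2)2BCl, can be made from either enantiomer of menthone.

**Route**

Step 1
Reactants: 1 2,3-dihydroxy-4-methoxybenzaldehyde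
Product: 2 2,3-bis(benzyloxy)-4-methoxybenzaldehyde
Conditions: BnBr, K2CO3, DMF, 60 °C
Reagents that add atoms: benzyl bromide, BrCc1ccccc1
Why: Williamson ether synthesis; both phenoxides, including the 2-hydroxyl hydrogen-bonded to the aldehyde, should be alkylated with excess base and gentle heating, and no stereocentre is formed.

Step 2
Reactants: 2 2,3-bis(benzyloxy)-4-methoxybenzaldehyde
Product: 3 rac-1-[2,3-bis(benzyloxy)-4-methoxyphenyl]-2-methoxyethan-1-ol
Conditions: MeOCH2MgCl (from MeOCH2Cl, Mg, cat. HgCl2, THF, −25 °C), THF, −30 → 0 °C; aq NH4Cl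
Reagents that add atoms: methoxymethylmagnesium chloride, COC[Mg]Cl (made in the flask from chloromethyl methyl ether, COCCl, and Mg)
Why: Grignard 1,2-addition of the methoxymethyl reagent to the aryl aldehyde should give the secondary alcohol as a racemate, which does not matter because the carbinol is oxidised in step 3.

Step 3
Reactants: 3 rac-1-[2,3-bis(benzyloxy)-4-methoxyphenyl]-2-methoxyethan-1-ol
Product: 4 1-[2,3-bis(benzyloxy)-4-methoxyphenyl]-2-methoxyethan-1-one
Conditions: Dess–Martin periodinane, CH2Cl2, 0 °C → rt
Reagents that add atoms: none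
Why: Dess–Martin oxidation of a benzylic secondary alcohol is mild enough to leave the benzyl ethers, methyl ethers and the electron-rich ring untouched.

Step 4
Reactants: 4 1-[2,3-bis(benzyloxy)-4-methoxyphenyl]-2-methoxyethan-1-one; 5 3-(benzyloxy)-4-methoxybenzaldehyde
Product: 8 (2R,3R)-1-[2,3-bis(benzyloxy)-4-methoxyphenyl]-3-[3-(benzyloxy)-4-methoxyphenyl]-3-hydroxy-2-methoxypropan-1-one, via E-enol borinate 6 (not isolated), via boron aldolate 7 (not isolated)
Conditions: (MenthCH2)2BCl (the enantiomer that delivers (2R,3R)-8), Et3N, Et2O, −78 → 0 °C; then 5, −78 → −20 °C; then pH 7 buffer, MeOH, H2O2, 0 °C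
Reagents that add atoms: none
Why: Asymmetric boron aldol reaction; the dialkylboron chloride with Et3N should enolise the aryl ketone to the E-enol borinate (methoxy trans to O–B), which adds to the aldehyde through a closed six-membered chair transition state to give the 2,3-anti adduct, while the chiral menthylmethyl ligands direct attack to the Si face of the aldehyde, setting C3 as R and, through the anti relationship, C2 as R.

Step 5
Reactants: 8 (2R,3R)-1-[2,3-bis(benzyloxy)-4-methoxyphenyl]-3-[3-(benzyloxy)-4-methoxyphenyl]-3-hydroxy-2-methoxypropan-1-one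
Product: 9 (2R,3R)-1-(2,3-dihydroxy-4-methoxyphenyl)-3-hydroxy-3-(3-hydroxy-4-methoxyphenyl)-2-methoxypropan-1-one
Conditions: H2 (1 atm), 10% Pd/C, EtOAc, rt; filtered under Ar and used at once
Reagents that add atoms: none
Why: Heterogeneous catalytic hydrogenolysis should cleave the three aryl benzyl ethers in a neutral aprotic medium that spares the secondary benzylic alcohol and the aryl ketone, and neither stereocentre is touched.

Step 6
Reactants: 9 (2R,3R)-1-(2,3-dihydroxy-4-methoxyphenyl)-3-hydroxy-3-(3-hydroxy-4-methoxyphenyl)-2-methoxypropan-1-one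
Product: 11 (2R,3R)-5,6-dihydroxy-2-(3-hydroxy-4-methoxyphenyl)-3,7-dimethoxychroman-4-one, via acyl ortho-quinone 10 (not isolated)
Conditions: undivided cell, graphite-felt anode, Pt-wire cathode, 0.1 M LiClO4 in MeCN/(CF3)2CHOH 9:1, constant potential at the first anodic wave of 9 (located by cyclic voltammetry), 0 °C, Ar, about 2 F/mol; then aq Na2S2O4, EtOAc
Reagents that add atoms: none
Why: Two-electron, two-proton oxidation at carbon should convert the ring A catechol, the most easily oxidised unit in 9 (the ring B monophenol and the aryl methyl ethers lie higher), into acyl ortho-quinone 10, in which the future C8a is the β-carbon of both the C5 quinone carbonyl and the exocyclic C4 ketone. The C2 hydroxyl then adds to that carbon in an intramolecular oxa-Michael addition and enolisation of the adduct restores the aromatic 5,6-catechol, now carrying O1; the closest known reaction type is the anodic or chemical oxidation of catechols to ortho-quinones with conjugate addition of a tethered amine, carboxylate or hydroxyl group and rearomatisation. Ring C closes in a 6-endo-trig mode, the same geometry as the oxa-Michael closure of 2'-hydroxychalcones to flavanones. No stereocentre is formed: the C2–O bond of the carbinol is never broken and C3 is not deprotonated in the base-free medium, so the (2R,3R) configuration of 9 is carried into 11. The step needs oxidation of the catechol only, which the controlled potential secures, and attack of the tethered hydroxyl at C8a and not of an outside nucleophile at C8, which the six-membered tether, the double activation of C8a and the non-nucleophilic electrolyte and fluoroalcohol secure; hemiketal formation at the C5 carbonyl is reversible and drains into the aromatic product. Because product catechol 11 is more electron-rich than 9 and may be drawn into the oxidation, the Na2S2O4 work-up is included to return any of its quinone to 11.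

**Compound list**

1 | 2,3-dihydroxy-4-methoxybenzaldehyde | COc1ccc(C=O)c(O)c1O | starting material
2 | 2,3-bis(benzyloxy)-4-methoxybenzaldehyde | COc1ccc(C=O)c(OCc2ccccc2)c1OCc1ccccc1 | intermediate
3 | rac-1-[2,3-bis(benzyloxy)-4-methoxyphenyl]-2-methoxyethan-1-ol | COCC(O)c1ccc(OC)c(OCc2ccccc2)c1OCc1ccccc1 | intermediate
4 | 1-[2,3-bis(benzyloxy)-4-methoxyphenyl]-2-methoxyethan-1-one | COCC(=O)c1ccc(OC)c(OCc2ccccc2)c1OCc1ccccc1 | intermediate
5 | 3-(benzyloxy)-4-methoxybenzaldehyde (O-benzylisovanillin) | COc1ccc(C=O)cc1OCc1ccccc1 | starting material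
6 | (E)-1-[2,3-bis(benzyloxy)-4-methoxyphenyl]-2-methoxyethenyl bis(menthylmethyl)borinate (one enantiomer; configuration of the menthyl groups not encoded in the SMILES of 6 and 7) | CO/C=C(/OB(CC1CC(C)CCC1C(C)C)CC1CC(C)CCC1C(C)C)c1ccc(OC)c(OCc2ccccc2)c1OCc1ccccc1 | intermediate
7 | O-[bis(menthylmethyl)boryl] derivative of 8 at the C3 oxygen (boron aldolate) | COc1ccc([C@@H](OB(CC2CC(C)CCC2C(C)C)CC2CC(C)CCC2C(C)C)[C@@H](OC)C(=O)c2ccc(OC)c(OCc3ccccc3)c2OCc2ccccc2)cc1OCc1ccccc1 | intermediate
8 | (2R,3R)-1-[2,3-bis(benzyloxy)-4-methoxyphenyl]-3-[3-(benzyloxy)-4-methoxyphenyl]-3-hydroxy-2-methoxypropan-1-one | COc1ccc([C@@H](O)[C@@H](OC)C(=O)c2ccc(OC)c(OCc3ccccc3)c2OCc2ccccc2)cc1OCc1ccccc1 | intermediate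
9 | (2R,3R)-1-(2,3-dihydroxy-4-methoxyphenyl)-3-hydroxy-3-(3-hydroxy-4-methoxyphenyl)-2-methoxypropan-1-one | COc1ccc([C@@H](O)[C@@H](OC)C(=O)c2ccc(OC)c(O)c2O)cc1O | intermediate
10 | 3-[(2R,3R)-3-hydroxy-3-(3-hydroxy-4-methoxyphenyl)-2-methoxypropanoyl]-6-methoxycyclohexa-3,5-diene-1,2-dione | COc1ccc([C@@H](O)[C@@H](OC)C(=O)C2=CC=C(OC)C(=O)C2=O)cc1O | intermediate
11 | (2R,3R)-5,6-dihydroxy-2-(3-hydroxy-4-methoxyphenyl)-3,7-dimethoxychroman-4-one | COc1ccc([C@H]2Oc3cc(OC)c(O)c(O)c3C(=O)[C@@H]2OC)cc1O | target

Total step count: 6
Longest linear sequence: 6 steps (1 → 2 → 3 → 4 → 8 → 9 → 11)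

**Steps most likely to fail**

Step 6. The product catechol is more electron-rich than 9 and may be oxidised in its place, leaving the conversion stalled at mixed oxidation levels; an anode film may also stop the current before cyclisation is complete. The fallback sets out from 9 and uses a homogeneous oxidant in deliberate excess: o-chloranil (2.2 equiv) in dry MeCN, −20 °C → rt. This should take 9 through 10 and the cyclised catechol on to the isolable ring A quinone of the product, (2R,3R)-2-(3-hydroxy-4-methoxyphenyl)-3,7-dimethoxy-2,3-dihydrochromene-4,5,6-trione F1. F1 is separated from tetrachlorocatechol and reduced with aqueous Na2S2O4 in EtOAc, coming back to the route at 11.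

Step 4. The chiral ligands may discriminate poorly between the faces on this α-alkoxy aryl ketone enolate, giving low enantiomeric purity, and loss of enolate geometry would add syn adduct. The fallback sets out from 4 and 5 and separates diastereo- and enantiocontrol. Achiral dicyclohexylboron chloride with Et3N in Et2O should give the (E)-1-[2,3-bis(benzyloxy)-4-methoxyphenyl]-2-methoxyethenyl dicyclohexylborinate F2, which adds to 5 to give the racemic anti dicyclohexylboron aldolate F3. Oxidative work-up then gives racemic anti 8, any syn isomer being removed on silica. The enantiomers are separated by preparative chromatography on a chiral stationary phase, the (2S,3S)-enantiomer of 8 F4 is discarded, and the route is rejoined at 8.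

Step 5. The benzylic C–OH bond may be hydrogenolysed in competition with O-debenzylation; in addition, once the 2-hydroxyl ortho to the ketone is free, dehydration and ring closure through that phenol would lead to the isomeric flavanone skeleton on prolonged contact with the catalyst. The fallback sets out from 8 and removes the benzyl groups without hydrogen: BCl3 with pentamethylbenzene as cation scavenger in CH2Cl2 at −78 °C, quenched cold with MeOH. This should cleave the three aryl benzyl ethers while the methyl ethers and the carbinol survive at that temperature, and it comes back to the route at 9 with no new intermediate.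

**Further compounds**

F1 | step 6 | (2R,3R)-2-(3-hydroxy-4-methoxyphenyl)-3,7-dimethoxy-2,3-dihydrochromene-4,5,6-trione | COc1ccc([C@H]2OC3=C(C(=O)C(=O)C(OC)=C3)C(=O)[C@@H]2OC)cc1O
F2 | step 4 | (E)-1-[2,3-bis(benzyloxy)-4-methoxyphenyl]-2-methoxyethenyl dicyclohexylborinate | CO/C=C(/OB(C1CCCCC1)C1CCCCC1)c1ccc(OC)c(OCc2ccccc2)c1OCc1ccccc1
F3 | step 4 | rac-(2R*,3R*) O-(dicyclohexylboryl) aldolate of 8 (one enantiomer drawn) | COc1ccc([C@@H](OB(C2CCCCC2)C2CCCCC2)[C@@H](OC)C(=O)c2ccc(OC)c(OCc3ccccc3)c2OCc2ccccc2)cc1OCc1ccccc1
F4 | step 4 | (2S,3S)-1-[2,3-bis(benzyloxy)-4-methoxyphenyl]-3-[3-(benzyloxy)-4-methoxyphenyl]-3-hydroxy-2-methoxypropan-1-one | COc1ccc([C@H](O)[C@H](OC)C(=O)c2ccc(OC)c(OCc3ccccc3)c2OCc2ccccc2)cc1OCc1ccccc1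
F0 | step 5 | none | none
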